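**Plan**

1. Retrosynthesis: after removal of twelve O‑benzyl groups, the pyran ring of the middle unit is cut at O1–C2 and C4–C4a (formal [3+3]) into resorcinol 14 (top unit bearing the future middle A‑ring) and epoxy carbinol 20 (bottom unit bearing C4–C3–C2 and the B‑ring). 14 is cut at C4(top)–C8(middle), with cyclohexane‑1,3‑dione as resorcinol surrogate, and at the top pyran ring; 20 is cut at C8(bottom)–C4. One cis‑epoxy aldehyde 5 supplies both three‑carbon pieces.
2. Forward: Z‑cinnamate → cis‑glycidate → aldehyde 5; top pyran ring (aryllithium addition, 6‑endo epoxide opening) → C‑4 alkylation of the dione → aromatisation to 14. Epicatechin → pentabenzyl ether → 8‑bromide → 8‑lithio + 5 → 20. Then 14 + 20 close the middle pyran ring in one operation (22), and hydrogenolysis gives the target.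
3. Enabling feature: C‑4 of the middle unit is benzylic to C‑8 of the bottom A‑ring (ortho to O‑1 and O‑7, para to O‑5), so a C‑4 hydroxyl ionises under mild acid. The middle A‑ring is a resorcinol substituted at the carbon between its oxygens (C‑8), so its two OH/ortho‑CH pairs (O‑1/C‑4a and O‑7/C‑6) are equivalent by rotation about C4(top)–C8 and either gives the same chroman. C‑2 is benzylic to the pyrogallol ring, so the phenol opens a C2–C3 epoxide 6‑endo.
4. Stereochemistry: bottom C‑2/C‑3 come from (−)‑epicatechin. C‑2/C‑3 of the top and middle units come from the Jacobsen epoxide (C‑3 retained, C‑2 inverted in each ring closure; cis‑epoxide gives 2,3‑cis). Top C‑4 is set by trans addition to the cyclic cation (4β); middle C‑4 by face selection on the acyclic cation next to the cis‑epoxide (4α, all‑cis).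

Key step: step 11

Remark: the target is read as epirobinetinidol‑(4β→8)‑epirobinetinidol‑(4α→8)‑epicatechin: top unit 2R,3R,4R (2,3‑cis‑3,4‑trans), middle unit 2R,3R,4S (all‑cis), bottom unit 2R,3R.
Assumption: 5‑(benzyloxy)‑2‑bromophenol (6) is taken as a catalogue compound; otherwise it is one O‑benzylation away from 4‑bromoresorcinol.

**Route**

Step 1
Reactants: 1 3,4,5‑tris(benzyloxy)benzaldehyde; 2 methyl bis(2,2,2‑trifluoroethyl)phosphonoacetate
Product: 3 methyl (Z)‑3‑[3,4,5‑tris(benzyloxy)phenyl]prop‑2‑enoate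
Conditions: KHMDS, 18‑crown‑6, THF, −78 °C
Reagents that add atoms: none
Why: Still–Gennari variant of the Horner–Wadsworth–Emmons olefination, in which the electron‑poor phosphonate under dissociating conditions eliminates faster than the adducts equilibrate, should give the Z‑cinnamate needed for a cis‑epoxide.

Step 2
Reactants: 3 methyl (Z)‑3‑[3,4,5‑tris(benzyloxy)phenyl]prop‑2‑enoate
Product: 4 methyl (2S,3S)‑3‑[3,4,5‑tris(benzyloxy)phenyl]oxirane‑2‑carboxylate (cis)
Conditions: (S,S)‑Jacobsen Mn(salen)Cl (6 mol%), 4‑phenylpyridine N‑oxide (0.25 equiv), aq. NaOCl (pH 11.3), CH2Cl2, 4 °C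
Reagents that add atoms: sodium hypochlorite, [Na+].[O-]Cl
Why: Jacobsen–Katsuki epoxidation, for which cis‑cinnamate esters are favoured substrates; side‑on approach of the cis‑alkene to the (salen)Mn‑oxo species sets both epoxide carbons (2S,3S expected with the (S,S)‑catalyst, the mirror image of the (R,R)‑catalyst/(2R,3R)‑glycidate pairing of ethyl cis‑cinnamate), and the N‑oxide additive limits leakage to the trans‑epoxide.

Step 3
Reactants: 4 methyl (2S,3S)‑3‑[3,4,5‑tris(benzyloxy)phenyl]oxirane‑2‑carboxylate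
Product: 5 (2S,3S)‑3‑[3,4,5‑tris(benzyloxy)phenyl]oxirane‑2‑carbaldehyde (cis)
Conditions: DIBAL‑H (1.1 equiv), CH2Cl2, −78 °C; MeOH, then aq. Rochelle salt
Reagents that add atoms: none
Why: partial ester reduction with DIBAL‑H at −78 °C, where the aluminium hemiacetal, held by chelation to the epoxide oxygen, should survive until the quench; the epoxide stereocentres are not touched.

Step 4
Reactants: 6 5‑(benzyloxy)‑2‑bromophenol; 5 (2S,3S)‑3‑[3,4,5‑tris(benzyloxy)phenyl]oxirane‑2‑carbaldehyde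
Product: 9 (2R,3R)‑7‑(benzyloxy)‑2‑[3,4,5‑tris(benzyloxy)phenyl]chromane‑3,4‑diol (2,3‑cis; C‑4 epimers), via dilithio phenoxide 7 (not isolated), via hydroxy epoxide 8 (not isolated)
Conditions: n‑BuLi (2.1 equiv), Et2O/THF, −78 → 0 °C; 5, −78 °C; AcOH, −78 °C; then crude, PPTS (10 mol%), CH2Cl2, 0 °C → rt
Reagents that add atoms: none
Why: bromine–lithium exchange and 1,2‑addition of the aryllithium to the aldehyde form C4–C4a, and the acid‑catalysed 6‑endo‑tet opening of the cis‑epoxide by the phenol at the benzylic carbon (inversion at C‑2, C‑3 retained) should give the 2,3‑cis (2R,3R) flavan‑3,4‑diol; the C‑4 carbinol is formed without control and is erased in step 5.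

Step 5
Reactants: 9 (2R,3R)‑7‑(benzyloxy)‑2‑[3,4,5‑tris(benzyloxy)phenyl]chromane‑3,4‑diol; 10 cyclohexane‑1,3‑dione
Product: 11 2‑[(2R,3R,4R)‑7‑(benzyloxy)‑3‑hydroxy‑2‑[3,4,5‑tris(benzyloxy)phenyl]chroman‑4‑yl]‑3‑hydroxycyclohex‑2‑en‑1‑one (enol form of the 2‑substituted 1,3‑dione; 2,3‑cis‑3,4‑trans)
Conditions: 10 (5 equiv), p‑TsOH·H2O (10 mol%), MeCN/CH2Cl2, 0 °C → rt
Reagents that add atoms: none
Why: acid‑catalysed benzylic substitution (flavan‑3,4‑diol condensation, SN1) with the dione enol, whose only nucleophilic carbon is C‑2; the 7‑benzyloxy‑stabilised C‑4 cation should be attacked on the face anti to the axial 3‑hydroxyl, giving the 3,4‑trans (4β, 4R) product as in couplings of 2,3‑cis flavan C‑4 cations.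

Step 6
Reactants: 11 2‑[(2R,3R,4R)‑7‑(benzyloxy)‑3‑hydroxy‑2‑[3,4,5‑tris(benzyloxy)phenyl]chroman‑4‑yl]‑3‑hydroxycyclohex‑2‑en‑1‑one
Product: 14 (2R,3R,4R)‑7‑(benzyloxy)‑4‑(2,6‑dihydroxyphenyl)‑2‑[3,4,5‑tris(benzyloxy)phenyl]chroman‑3‑ol, via silyl dienol ether 12 (not isolated), via aryl silyl ether 13 (not isolated)
Conditions: TMSOTf (3.5 equiv), Et3N (5 equiv), CH2Cl2, 0 °C; hexane, filter, concentrate; DDQ (1.05 equiv), PhMe, 0 °C; filter; K2CO3 (cat.), MeOH, rt
Reagents that add atoms: none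
Why: double soft enolisation gives the 1,3‑bis(silyloxy)cyclohexa‑1,3‑diene, which DDQ should dehydrogenate (hydride abstraction, proton loss) much faster than any benzylic position, and methanolysis frees the hydroxyls; the dione thus delivers a resorcinol bonded through C‑2, a position resorcinol itself does not offer to electrophiles.

Step 7
Reactants: 15 (−)‑epicatechin
Product: 16 5,7,3',4'‑tetra‑O‑benzyl‑(−)‑epicatechin
Conditions: BnBr (4.4 equiv), K2CO3, DMF, 0 °C → rt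
Reagents that add atoms: benzyl bromide, BrCc1ccccc1
Why: Williamson etherification of the four phenols with a base too weak for the secondary alcohol and mild enough to leave C‑2 unepimerised.

Step 8
Reactants: 16 5,7,3',4'‑tetra‑O‑benzyl‑(−)‑epicatechin
Product: 17 3,5,7,3',4'‑penta‑O‑benzyl‑(−)‑epicatechin
Conditions: NaH, BnBr, n‑Bu4NI (cat.), THF/DMF, 0 °C → rt
Reagents that add atoms: benzyl bromide, BrCc1ccccc1
Why: Williamson etherification of the secondary alcohol via its sodium alkoxide, so that no acidic proton interferes in step 10 and every protecting group falls in the last step.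

Step 9
Reactants: 17 3,5,7,3',4'‑penta‑O‑benzyl‑(−)‑epicatechin
Product: 18 8‑bromo‑3,5,7,3',4'‑penta‑O‑benzyl‑(−)‑epicatechin
Conditions: NBS (1.0 equiv), CH2Cl2, −78 °C → rt
Reagents that add atoms: N‑bromosuccinimide, O=C1CCC(=O)N1Br
Why: electrophilic aromatic bromination, which for 5,7‑di‑O‑benzyl flavans goes to C‑8 and not to C‑6, the position flanked by two benzyloxy groups.

Step 10
Reactants: 18 8‑bromo‑3,5,7,3',4'‑penta‑O‑benzyl‑(−)‑epicatechin; 5 (2S,3S)‑3‑[3,4,5‑tris(benzyloxy)phenyl]oxirane‑2‑carbaldehyde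
Product: 20 8‑{hydroxy[(2R,3S)‑3‑[3,4,5‑tris(benzyloxy)phenyl]oxiran‑2‑yl]methyl}‑3,5,7,3',4'‑penta‑O‑benzyl‑(−)‑epicatechin (carbinol epimers), via aryllithium 19 (not isolated)
Conditions: n‑BuLi (1.05 equiv), THF, −78 °C; 5 (1.1 equiv), −78 °C; aq. NH4Cl; Et3N‑deactivated silica
Reagents that add atoms: none
Why: bromine–lithium exchange and 1,2‑addition of the aryllithium to the aldehyde at −78 °C, faster than attack on the epoxide; the carbinol configuration is irrelevant because this carbon is ionised in step 11.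

Step 11
Reactants: 20 8‑{hydroxy[(2R,3S)‑3‑[3,4,5‑tris(benzyloxy)phenyl]oxiran‑2‑yl]methyl}‑3,5,7,3',4'‑penta‑O‑benzyl‑(−)‑epicatechin; 14 (2R,3R,4R)‑7‑(benzyloxy)‑4‑(2,6‑dihydroxyphenyl)‑2‑[3,4,5‑tris(benzyloxy)phenyl]chroman‑3‑ol
Product: 22 7,3',4',5'‑tetra‑O‑benzyl‑epirobinetinidol‑(4β→8)‑3',4',5'‑tri‑O‑benzyl‑epirobinetinidol‑(4α→8)‑3,5,7,3',4'‑penta‑O‑benzyl‑epicatechin (top 2R,3R,4R; middle 2R,3R,4S; bottom 2R,3R; free OH at top C‑3, middle C‑3 and middle C‑7), via Friedel-Crafts adduct 21 (not isolated)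
Conditions: 14 (1.5 equiv), (±)‑CSA (10 mol%), 4 Å MS, CH2Cl2/HFIP (9:1), slow addition of 20, −40 → 0 °C; Et3N quench
Reagents that add atoms: none
Why: Proposed new method: mild acid ionises the C‑4 hydroxyl of 20 to a cation that is an ortho/para‑quinone‑methide oxocarbenium of the bottom A‑ring, while the epoxide, whose benzylic carbon has only the weaker 3,4,5‑trialkoxyphenyl donor, stays closed; the free resorcinol ring of 14 adds through the carbon ortho to one hydroxyl and para to the other (C4–C4a bond, adduct 21), and the neighbouring phenol then opens the hydrogen‑bonded epoxide at its benzylic carbon (O1–C2 bond). The closest known reaction types are the acid‑catalysed Friedel–Crafts coupling of C‑4‑activated flavans with phenolic units and the acid‑catalysed cyclisation of 2‑(2,3‑epoxy‑3‑arylpropyl)phenols to flavan‑3‑ols, joined here into one formal [3+3] annulation. The pyran ring closes 6‑endo‑tet at the distal epoxide carbon, preferred over 5‑exo because that carbon is benzylic. C‑3 is carried over from the epoxide, C‑2 is set by inversion in the epoxide opening (cis‑epoxide to 2,3‑cis), and C‑4 is set in the Friedel–Crafts step, where allylic 1,3‑strain with the ortho oxygens of the bottom A‑ring holds H‑3 in the plane of the cation and the arene should add to the face syn to the epoxide oxygen, away from the epoxide C‑2 and its cis aryl group, which gives 3,4‑cis (4S). The step needs site selectivity for the free resorcinol over the benzylated rings (including self‑condensation at C‑6 of 20): only a free phenol can take up the cation at oxygen and hand it to the ortho carbon, alkylation of any ring by so stabilised a cation is reversible, and only 21 is drained irreversibly by ring closure, with the excess of 14 helping further. Regiochemistry within the resorcinol needs no control, because rotation about the C4(top)–C8 bond makes its two OH/ortho‑CH pairs equivalent.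

Step 12
Reactants: 22 dodeca‑O‑benzyl trimer
Product: 23 epirobinetinidol‑(4β→8)‑epirobinetinidol‑(4α→8)‑epicatechin (CNP0115797.2)
Conditions: H2 (1 atm), 20% Pd(OH)2/C, THF/MeOH/H2O, rt; filtration and freeze‑drying under inert gas
Reagents that add atoms: none
Why: hydrogenolysis of the twelve benzyl ethers over Pearlman's catalyst, under which the cyclic benzylic C2–O1 bonds and the diarylmethine C–C bonds of benzylated proanthocyanidin oligomers persist; no stereocentre is affected.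

**Compound list**

1 | 3,4,5‑tris(benzyloxy)benzaldehyde | O=Cc1cc(OCc2ccccc2)c(OCc2ccccc2)c(OCc2ccccc2)c1 | starting material
2 | methyl bis(2,2,2‑trifluoroethyl)phosphonoacetate | COC(=O)CP(=O)(OCC(F)(F)F)OCC(F)(F)F | starting material
3 | methyl (Z)‑3‑[3,4,5‑tris(benzyloxy)phenyl]prop‑2‑enoate | COC(=O)/C=C\c1cc(OCc2ccccc2)c(OCc2ccccc2)c(OCc2ccccc2)c1 | intermediate
4 | methyl (2S,3S)‑3‑[3,4,5‑tris(benzyloxy)phenyl]oxirane‑2‑carboxylate (cis) | COC(=O)[C@H]1O[C@H]1c1cc(OCc2ccccc2)c(OCc2ccccc2)c(OCc2ccccc2)c1 | intermediate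
5 | (2S,3S)‑3‑[3,4,5‑tris(benzyloxy)phenyl]oxirane‑2‑carbaldehyde (cis) | O=C[C@H]1O[C@H]1c1cc(OCc2ccccc2)c(OCc2ccccc2)c(OCc2ccccc2)c1 | intermediate
6 | 5‑(benzyloxy)‑2‑bromophenol | Oc1cc(OCc2ccccc2)ccc1Br | starting material
7 | lithium 5‑(benzyloxy)‑2‑lithiophenoxide | [Li]Oc1cc(OCc2ccccc2)ccc1[Li] | intermediate
8 | 5‑(benzyloxy)‑2‑{hydroxy[(2R,3S)‑3‑[3,4,5‑tris(benzyloxy)phenyl]oxiran‑2‑yl]methyl}phenol (carbinol epimers) | Oc1cc(OCc2ccccc2)ccc1C(O)[C@H]1O[C@H]1c1cc(OCc2ccccc2)c(OCc2ccccc2)c(OCc2ccccc2)c1 | intermediate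
9 | (2R,3R)‑7‑(benzyloxy)‑2‑[3,4,5‑tris(benzyloxy)phenyl]chromane‑3,4‑diol (2,3‑cis; C‑4 epimers) | c1ccccc1COc1ccc2c(c1)O[C@H](c1cc(OCc3ccccc3)c(OCc3ccccc3)c(OCc3ccccc3)c1)[C@H](O)C2O | intermediate
10 | cyclohexane‑1,3‑dione | O=C1CCCC(=O)C1 | starting material
11 | 2‑[(2R,3R,4R)‑7‑(benzyloxy)‑3‑hydroxy‑2‑[3,4,5‑tris(benzyloxy)phenyl]chroman‑4‑yl]‑3‑hydroxycyclohex‑2‑en‑1‑one (enol of the 1,3‑dione) | c1ccccc1COc1ccc2c(c1)O[C@H](c1cc(OCc3ccccc3)c(OCc3ccccc3)c(OCc3ccccc3)c1)[C@H](O)[C@H]2C1=C(O)CCCC1=O | intermediate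
12 | 3‑O‑trimethylsilyl ether of 11 with the dione as its 1,3‑bis(trimethylsilyloxy)cyclohexa‑1,3‑dien‑2‑yl form | c1ccccc1COc1ccc2c(c1)O[C@H](c1cc(OCc3ccccc3)c(OCc3ccccc3)c(OCc3ccccc3)c1)[C@H](O[Si](C)(C)C)[C@H]2C1=C(O[Si](C)(C)C)CCC=C1O[Si](C)(C)C | intermediate
13 | (2R,3R,4R)‑7‑(benzyloxy)‑4‑[2,6‑bis(trimethylsilyloxy)phenyl]‑3‑(trimethylsilyloxy)‑2‑[3,4,5‑tris(benzyloxy)phenyl]chromane | c1ccccc1COc1ccc2c(c1)O[C@H](c1cc(OCc3ccccc3)c(OCc3ccccc3)c(OCc3ccccc3)c1)[C@H](O[Si](C)(C)C)[C@H]2c1c(O[Si](C)(C)C)cccc1O[Si](C)(C)C | intermediate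
14 | (2R,3R,4R)‑7‑(benzyloxy)‑4‑(2,6‑dihydroxyphenyl)‑2‑[3,4,5‑tris(benzyloxy)phenyl]chroman‑3‑ol | c1ccccc1COc1ccc2c(c1)O[C@H](c1cc(OCc3ccccc3)c(OCc3ccccc3)c(OCc3ccccc3)c1)[C@H](O)[C@H]2c1c(O)cccc1O | intermediate
15 | (−)‑epicatechin, (2R,3R)‑2‑(3,4‑dihydroxyphenyl)chromane‑3,5,7‑triol | Oc1cc(O)c2c(c1)O[C@H](c1ccc(O)c(O)c1)[C@H](O)C2 | starting material
16 | 5,7,3',4'‑tetra‑O‑benzyl‑(−)‑epicatechin | c1ccccc1COc1cc(OCc3ccccc3)c2c(c1)O[C@H](c1ccc(OCc3ccccc3)c(OCc3ccccc3)c1)[C@H](O)C2 | intermediate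
17 | 3,5,7,3',4'‑penta‑O‑benzyl‑(−)‑epicatechin | c1ccccc1COc1cc(OCc3ccccc3)c2c(c1)O[C@H](c1ccc(OCc3ccccc3)c(OCc3ccccc3)c1)[C@H](OCc1ccccc1)C2 | intermediate
18 | 8‑bromo‑3,5,7,3',4'‑penta‑O‑benzyl‑(−)‑epicatechin | c1ccccc1COc1cc(OCc3ccccc3)c2c(c1Br)O[C@H](c1ccc(OCc3ccccc3)c(OCc3ccccc3)c1)[C@H](OCc1ccccc1)C2 | intermediate
19 | 8‑lithio‑3,5,7,3',4'‑penta‑O‑benzyl‑(−)‑epicatechin | c1ccccc1COc1cc(OCc3ccccc3)c2c(c1[Li])O[C@H](c1ccc(OCc3ccccc3)c(OCc3ccccc3)c1)[C@H](OCc1ccccc1)C2 | intermediate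
20 | 8‑{hydroxy[(2R,3S)‑3‑[3,4,5‑tris(benzyloxy)phenyl]oxiran‑2‑yl]methyl}‑3,5,7,3',4'‑penta‑O‑benzyl‑(−)‑epicatechin (carbinol epimers) | c1ccccc1COc1cc(OCc3ccccc3)c2c(c1C(O)[C@H]1O[C@H]1c1cc(OCc3ccccc3)c(OCc3ccccc3)c(OCc3ccccc3)c1)O[C@H](c1ccc(OCc3ccccc3)c(OCc3ccccc3)c1)[C@H](OCc1ccccc1)C2 | intermediate
21 | Friedel–Crafts adduct: 14 alkylated at C‑3 of its 2,6‑dihydroxyphenyl ring by the methine carbon of 20, cis‑epoxide intact, methine configured as C‑4 of 22 | c1ccccc1COc1ccc2c(c1)O[C@H](c1cc(OCc3ccccc3)c(OCc3ccccc3)c(OCc3ccccc3)c1)[C@H](O)[C@H]2c1c(O)ccc(c1O)[C@@H](c1c(OCc3ccccc3)cc(OCc3ccccc3)c2c1O[C@H](c1ccc(OCc3ccccc3)c(OCc3ccccc3)c1)[C@H](OCc3ccccc3)C2)[C@H]1O[C@H]1c1cc(OCc2ccccc2)c(OCc2ccccc2)c(OCc2ccccc2)c1 | intermediate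
22 | 7,3',4',5'‑tetra‑O‑benzyl‑epirobinetinidol‑(4β→8)‑3',4',5'‑tri‑O‑benzyl‑epirobinetinidol‑(4α→8)‑3,5,7,3',4'‑penta‑O‑benzyl‑epicatechin | c1ccccc1COc1ccc2c(c1)O[C@H](c1cc(OCc3ccccc3)c(OCc3ccccc3)c(OCc3ccccc3)c1)[C@H](O)[C@H]2c1c(O)ccc2c1O[C@H](c1cc(OCc3ccccc3)c(OCc3ccccc3)c(OCc3ccccc3)c1)[C@H](O)[C@@H]2c1c(OCc3ccccc3)cc(OCc3ccccc3)c2c1O[C@H](c1ccc(OCc3ccccc3)c(OCc3ccccc3)c1)[C@H](OCc3ccccc3)C2 | intermediate
23 | epirobinetinidol‑(4β→8)‑epirobinetinidol‑(4α→8)‑epicatechin (top 2R,3R,4R; middle 2R,3R,4S; bottom 2R,3R) | Oc1ccc2c(c1)O[C@H](c1cc(O)c(O)c(O)c1)[C@H](O)[C@H]2c1c(O)ccc2c1O[C@H](c1cc(O)c(O)c(O)c1)[C@H](O)[C@@H]2c1c(O)cc(O)c2c1O[C@H](c1ccc(O)c(O)c1)[C@H](O)C2 | target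

**Count**

Total steps: 12. Longest linear sequence: 8 steps (1, 2, 3, 4, 5, 6, 11, 12).

**Steps most likely to fail**

Step 11 (proposed new method). What may go wrong: addition of the arene to the other face of the cation, alkylation of a benzylated ring or self‑condensation at C‑6 of the bottom unit, and acid‑induced rearrangement of the epoxide before the phenol captures it. The fallback uses known reactions and sets the stereocentres by substrate‑controlled epoxidation after the C–C bond is in place; it sets out from 1, 19 and 14 and comes back to the route at 21. Ohira–Bestmann homologation of 1 gives 1,2,3‑tris(benzyloxy)‑5‑ethynylbenzene F1. Formylation of aryllithium 19 with DMF gives 8‑formyl‑3,5,7,3',4'‑penta‑O‑benzyl‑epicatechin F2. Addition of the lithium acetylide of F1 to F2 gives the 1,3‑diarylpropargylic alcohol F3. Acid‑catalysed propargylic Friedel–Crafts substitution of F3 with 14 gives the diarylmethine alkyne F4 as a pair of C‑4 epimers, formed without control. Lindlar semi‑hydrogenation gives the Z‑alkene F5, whose epimers are separated by chromatography. In the epimer shown, buffered mCPBA should attack the conformer with H‑4 eclipsing the alkene (allylic 1,3‑strain) on the face of the free phenol ring, which is both the hydrogen‑bonding and the less hindered side, to give epoxide 21. CSA then closes the ring 6‑endo to 22. The cost is the loss of the unwanted C‑4 epimer.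

Step 6. What may go wrong: incomplete double enol silylation and hydride abstraction by DDQ from benzylic C–H bonds other than those of the diene. The fallback avoids the dione altogether; it sets out from 9 and comes back at 14. Acid‑catalysed condensation of 9 (p‑TsOH, MeCN) with commercial 4,6‑dibromoresorcinol, whose C‑2 is the only free activated position, should give the 4β‑(3,5‑dibromo‑2,6‑dihydroxyphenyl) compound F6. Homogeneous palladium‑catalysed formate hydrodebromination (Pd(OAc)2, PPh3, HCO2H/Et3N, DMF), which leaves benzyl ethers in place, then gives 14.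

Step 2. What may go wrong: leakage to the trans‑epoxide through the stepwise radical pathway that an electron‑rich aryl group favours, insufficient enantioselectivity, and ring chlorination by hypochlorite. The fallback replaces the metal‑oxo epoxidation of the ester by a titanium–tartrate epoxidation of the allylic alcohol; it sets out from 3 and comes back at 5, bypassing step 3 as well. Full reduction of 3 with DIBAL‑H (2.2 equiv) gives (Z)‑3‑[3,4,5‑tris(benzyloxy)phenyl]prop‑2‑en‑1‑ol F7. Sharpless asymmetric epoxidation with Ti(OiPr)4, D‑(−)‑diethyl tartrate and TBHP should give [(2R,3S)‑3‑[3,4,5‑tris(benzyloxy)phenyl]oxiran‑2‑yl]methanol F8. Parikh–Doering oxidation then gives 5.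

**Further compounds**

F1 | step 11 | 1,2,3‑tris(benzyloxy)‑5‑ethynylbenzene | C#Cc1cc(OCc2ccccc2)c(OCc2ccccc2)c(OCc2ccccc2)c1
F2 | step 11 | 8‑formyl‑3,5,7,3',4'‑penta‑O‑benzyl‑(−)‑epicatechin | c1ccccc1COc1cc(OCc3ccccc3)c2c(c1C=O)O[C@H](c1ccc(OCc3ccccc3)c(OCc3ccccc3)c1)[C@H](OCc1ccccc1)C2
F3 | step 11 | 8‑{1‑hydroxy‑3‑[3,4,5‑tris(benzyloxy)phenyl]prop‑2‑yn‑1‑yl}‑3,5,7,3',4'‑penta‑O‑benzyl‑(−)‑epicatechin (carbinol epimers) | c1ccccc1COc1cc(OCc3ccccc3)c2c(c1C(O)C#Cc1cc(OCc3ccccc3)c(OCc3ccccc3)c(OCc3ccccc3)c1)O[C@H](c1ccc(OCc3ccccc3)c(OCc3ccccc3)c1)[C@H](OCc1ccccc1)C2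
F4 | step 11 | alkyne adduct: 14 alkylated at C‑3 of its 2,6‑dihydroxyphenyl ring by the propargylic carbon of F3 (C‑4 epimers) | c1ccccc1COc1ccc2c(c1)O[C@H](c1cc(OCc3ccccc3)c(OCc3ccccc3)c(OCc3ccccc3)c1)[C@H](O)[C@H]2c1c(O)ccc(c1O)C(c1c(OCc3ccccc3)cc(OCc3ccccc3)c2c1O[C@H](c1ccc(OCc3ccccc3)c(OCc3ccccc3)c1)[C@H](OCc3ccccc3)C2)C#Cc1cc(OCc2ccccc2)c(OCc2ccccc2)c(OCc2ccccc2)c1
F5 | step 11 | Z‑alkene from F4, methine configured as C‑4 of 22 | c1ccccc1COc1ccc2c(c1)O[C@H](c1cc(OCc3ccccc3)c(OCc3ccccc3)c(OCc3ccccc3)c1)[C@H](O)[C@H]2c1c(O)ccc(c1O)[C@@H](c1c(OCc3ccccc3)cc(OCc3ccccc3)c2c1O[C@H](c1ccc(OCc3ccccc3)c(OCc3ccccc3)c1)[C@H](OCc3ccccc3)C2)/C=C\c1cc(OCc2ccccc2)c(OCc2ccccc2)c(OCc2ccccc2)c1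
F6 | step 6 | (2R,3R,4R)‑7‑(benzyloxy)‑4‑(3,5‑dibromo‑2,6‑dihydroxyphenyl)‑2‑[3,4,5‑tris(benzyloxy)phenyl]chroman‑3‑ol | c1ccccc1COc1ccc2c(c1)O[C@H](c1cc(OCc3ccccc3)c(OCc3ccccc3)c(OCc3ccccc3)c1)[C@H](O)[C@H]2c1c(O)c(Br)cc(Br)c1O
F7 | step 2 | (Z)‑3‑[3,4,5‑tris(benzyloxy)phenyl]prop‑2‑en‑1‑ol | OC/C=C\c1cc(OCc2ccccc2)c(OCc2ccccc2)c(OCc2ccccc2)c1
F8 | step 2 | [(2R,3S)‑3‑[3,4,5‑tris(benzyloxy)phenyl]oxiran‑2‑yl]methanol (cis) | OC[C@H]1O[C@H]1c1cc(OCc2ccccc2)c(OCc2ccccc2)c(OCc2ccccc2)c1
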